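**Plan**
1.  Retrosynthesis: first the three O–Si bonds of a tris-silyl ether of the target (O7, O3', O4') are cut, then the aryl–vinyl bond C6–C1'' (Heck disconnection to a 6-iodoflavanone and a terminal alkene), and last the C6–I bond.
2.  Forward: no ring is built. The chromanone and catechol rings come intact from (2S)-eriodictyol, which is silylated, iodinated at C6, joined to the C10 chain in one Heck step and desilylated.
3.  Enabling features: C6 of ring A is the CH between O5 and O7, and the 5-OH sits in a six-membered hydrogen-bond chelate with the C4 carbonyl, so it stays unsilylated and steers iodination to C6. The chain ends in a monosubstituted C1''=C2'' vinyl group next to the C3'' branch, distinct from the trisubstituted C6''=C7'' alkene, and the benzylic C1''–H allows syn β-hydride elimination to the conjugated alkene.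
4.  Stereochemistry: C2 (S) comes from (2S)-eriodictyol and C3'' (S) from (S)-β-citronellene, both chiral pool and never touched. The C1''=C2'' E geometry comes from the syn-insertion/syn-elimination course of the Heck reaction.

Key step: step 3

Assumption: commercial (2S)-eriodictyol and (S)-β-citronellene are taken to be of high enantiomeric purity (to be checked by chiral HPLC and chiral GC before use); flavanone numbering is used and chain atoms are C1''–C8''.

**Step 1**
Reactants: 1 (2S)-eriodictyol
Product: 2 (2S)-2-[3,4-bis(tert-butyldimethylsilyloxy)phenyl]-7-(tert-butyldimethylsilyloxy)-5-hydroxychroman-4-one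
Conditions: TBSCl (3.3 equiv), imidazole (7 equiv), DMF, 0 °C → rt
Reagents that add atoms: tert-butyldimethylsilyl chloride (TBSCl), CC(C)(C)[Si](C)(C)Cl
Why: Phenol O-silylation (imidazole-promoted silyl ether formation) should cap the three free phenols O7, O3' and O4', whereas the 5-OH, held in a hydrogen bond to the C4 carbonyl and sterically shielded, stays free under these mild conditions, and imidazole is too weak a base to open the pyranone ring, so the C2 configuration is kept.

**Step 2**
Reactants: 2 (2S)-7,3',4'-tris-O-TBS-eriodictyol
Product: 3 (2S)-2-[3,4-bis(tert-butyldimethylsilyloxy)phenyl]-7-(tert-butyldimethylsilyloxy)-5-hydroxy-6-iodochroman-4-one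
Conditions: NIS (1.05 equiv), DMF, 0 °C → rt, dark
Reagents that add atoms: N-iodosuccinimide (NIS), O=C1CCC(=O)N1I
Why: Electrophilic aromatic iodination: in 5-hydroxy-7-O-substituted flavonoids NIS in DMF is known to attack C6, the position ortho to the free chelated phenol and between O5 and O7, in preference to C8 (which reacts when O5 is capped), the silylated catechol ring is much less activated, and the neutral medium spares the silyl ethers and C2.

**Step 3**
Reactants: 3 (2S)-6-iodo-7,3',4'-tris-O-TBS-eriodictyol, 4 (S)-β-citronellene [(3S)-3,7-dimethylocta-1,6-diene]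
Product: 5 (2S)-2-[3,4-bis(tert-butyldimethylsilyloxy)phenyl]-7-(tert-butyldimethylsilyloxy)-6-[(1E,3S)-3,7-dimethylocta-1,6-dien-1-yl]-5-hydroxychroman-4-one
Conditions: Pd(OAc)2 (10 mol %), P(o-tol)3 (25 mol %), Cy2NMe (2 equiv), 4 (4 equiv), degassed MeCN, 80 °C, sealed tube, Ar
Reagents that add atoms: none
Why: Mizoroki–Heck reaction: Pd(0) adds oxidatively into the C6–I bond of 3, the aryl–Pd species adds syn across the monosubstituted C1''=C2'' alkene of 4 with the aryl group going to the terminal carbon C1'', and syn β-hydride elimination of a benzylic C1''–H releases the C6–C1'' bond and the conjugated E-alkene in a single event, the amine taking up HI. The closest known reaction type is the Heck coupling of di-ortho-oxygenated aryl iodides, iodoflavonoids included, with terminal alkenes. No ring is closed and no stereocentre is formed: C2 and C3'' are carried in unchanged from 1 and 4, and the E geometry results from the syn-insertion/syn-elimination course, in which the aryl group and the branched chain lie anti in the elimination transition state. The step needs site selectivity (only C6 bears iodine), chemoselectivity for the vinyl group over the trisubstituted C6''=C7'' alkene (secured by the large difference in insertion rate), terminal insertion (secured by the C3'' branch next to the alkene and by the halide-bound neutral Pd pathway) and β-hydride elimination toward C1'' instead of toward C3''–H (favoured by conjugation with ring A). An excess of 4, a hindered tertiary amine and moderate temperature serve to limit Pd–H re-addition, which would move the double bond or erode C3'', and to leave the aryl silyl ethers and the base-labile C2 centre untouched.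

**Step 4**
Reactants: 5 (2S)-6-[(1E,3S)-3,7-dimethylocta-1,6-dien-1-yl]-7,3',4'-tris-O-TBS-eriodictyol
Product: 6 (2S)-2-(3,4-dihydroxyphenyl)-6-[(1E,3S)-3,7-dimethylocta-1,6-dien-1-yl]-5,7-dihydroxychroman-4-one (target)
Conditions: TBAF (3.3 equiv), AcOH (4 equiv), THF, 0 °C, Ar
Reagents that add atoms: none
Why: Fluoride-induced cleavage of the three aryl silyl ethers (desilylation) under acetic acid buffering should free the phenols at near-neutral pH, so that neither base-induced retro-oxa-Michael opening at C2 nor acid-induced reactions of the electron-rich styrene and the trisubstituted alkene intervene.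

**Compound list**
1 | (2S)-eriodictyol, (2S)-2-(3,4-dihydroxyphenyl)-5,7-dihydroxychroman-4-one | c1c(O)cc2c(c1O)C(=O)C[C@@H](c1ccc(O)c(O)c1)O2 | starting material
2 | (2S)-2-[3,4-bis(tert-butyldimethylsilyloxy)phenyl]-7-(tert-butyldimethylsilyloxy)-5-hydroxychroman-4-one | c1c(O[Si](C)(C)C(C)(C)C)cc2c(c1O)C(=O)C[C@@H](c1ccc(O[Si](C)(C)C(C)(C)C)c(O[Si](C)(C)C(C)(C)C)c1)O2 | intermediate
3 | (2S)-2-[3,4-bis(tert-butyldimethylsilyloxy)phenyl]-7-(tert-butyldimethylsilyloxy)-5-hydroxy-6-iodochroman-4-one | Ic1c(O[Si](C)(C)C(C)(C)C)cc2c(c1O)C(=O)C[C@@H](c1ccc(O[Si](C)(C)C(C)(C)C)c(O[Si](C)(C)C(C)(C)C)c1)O2 | intermediate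
4 | (S)-β-citronellene, (3S)-3,7-dimethylocta-1,6-diene | CC(C)=CCC[C@H](C)C=C | starting material
5 | (2S)-2-[3,4-bis(tert-butyldimethylsilyloxy)phenyl]-7-(tert-butyldimethylsilyloxy)-6-[(1E,3S)-3,7-dimethylocta-1,6-dien-1-yl]-5-hydroxychroman-4-one | CC(C)=CCC[C@H](C)/C=C/c1c(O[Si](C)(C)C(C)(C)C)cc2c(c1O)C(=O)C[C@@H](c1ccc(O[Si](C)(C)C(C)(C)C)c(O[Si](C)(C)C(C)(C)C)c1)O2 | intermediate
6 | (2S)-2-(3,4-dihydroxyphenyl)-6-[(1E,3S)-3,7-dimethylocta-1,6-dien-1-yl]-5,7-dihydroxychroman-4-one | CC(C)=CCC[C@H](C)/C=C/c1c(O)cc2c(c1O)C(=O)C[C@@H](c1ccc(O)c(O)c1)O2 | target

**Total step count:** 4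
**Longest linear sequence:** 4 (1 → 2 → 3 → 5 → 6)

**Steps most likely to fail**

Step 3 (Heck coupling). β-Hydride elimination toward C3''–H, or Pd–H re-addition and chain walking, could move the double bond out of conjugation and erode the C3'' configuration. Internal insertion could also compete, as could hydrodeiodination at the crowded aryl–Pd centre and slow amine-induced epimerisation at C2 on long heating. The fallback sets out from 3 and from commercial (S)-citronellal (CC(C)=CCC[C@H](C)CC=O) and comes back at 5. One-pot nonaflation–elimination of the aldehyde (nonafluorobutanesulfonyl fluoride, phosphazene base, DMF, −20 °C → rt) should give (3S)-3,7-dimethyloct-6-en-1-yne F1 with the same carbon count. Cp2Zr(H)Cl-catalysed syn hydroboration with pinacolborane should place boron at the terminus and give 2-[(1E,3S)-3,7-dimethylocta-1,6-dien-1-yl]-4,4,5,5-tetramethyl-1,3,2-dioxaborolane F2, leaving the trisubstituted alkene alone. Suzuki–Miyaura coupling of F2 with 3 (Pd(OAc)2/SPhos, aq. K3PO4, THF, 40 °C) then forms the same C6–C1'' bond. The E geometry is already present in the alkenylboronate as a result of the syn hydroboration, and the coupling involves no β-hydride elimination in which the alkene could move.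

Step 2 (iodination). Attack at C8 or double iodination could compete, because the bulky 7-O-silyl group crowds C6. The fallback sets out from 2 and comes back at 3, with the regioisomeric by-product recycled to 2, so that site-selective iodination is no longer required. The iodination is run to partial conversion and 3 is separated by chromatography from the C8 iodide (2S)-2-[3,4-bis(tert-butyldimethylsilyloxy)phenyl]-7-(tert-butyldimethylsilyloxy)-5-hydroxy-8-iodochroman-4-one F3. F3 is returned to 2 by hydrogenolytic deiodination (H2, Pd/C, Et3N, EtOAc), which meets no alkene at this stage, and is iodinated again.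

Step 4 (desilylation). Fluoride-generated phenoxides could trigger retro-oxa-Michael opening and loss of the C2 configuration. Adventitious acid could protonate the electron-rich styrene and start cyclisation onto the C6''=C7'' alkene or a phenol, and the free catechol could oxidise in air. The fallback sets out from 3 and comes back at 6 by changing the order of events. The silyl groups are removed before the chain is present (TBAF/AcOH, THF, 0 °C) to give (2S)-2-(3,4-dihydroxyphenyl)-5,7-dihydroxy-6-iodochroman-4-one F4. The Heck coupling of F4 with 4 is then run under the conditions of step 3 with one further equivalent of amine, free phenols being tolerated in Heck reactions, so that the diene never meets fluoride.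

**Further compounds**
F1 | step 3 | (3S)-3,7-dimethyloct-6-en-1-yne | CC(C)=CCC[C@H](C)C#C
F2 | step 3 | 2-[(1E,3S)-3,7-dimethylocta-1,6-dien-1-yl]-4,4,5,5-tetramethyl-1,3,2-dioxaborolane | CC(C)=CCC[C@H](C)/C=C/B1OC(C)(C)C(C)(C)O1
F3 | step 2 | (2S)-2-[3,4-bis(tert-butyldimethylsilyloxy)phenyl]-7-(tert-butyldimethylsilyloxy)-5-hydroxy-8-iodochroman-4-one | c1c(O[Si](C)(C)C(C)(C)C)c(I)c2c(c1O)C(=O)C[C@@H](c1ccc(O[Si](C)(C)C(C)(C)C)c(O[Si](C)(C)C(C)(C)C)c1)O2
F4 | step 4 | (2S)-2-(3,4-dihydroxyphenyl)-5,7-dihydroxy-6-iodochroman-4-one | Ic1c(O)cc2c(c1O)C(=O)C[C@@H](c1ccc(O)c(O)c1)O2
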